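## Retrosynthetic overview

1. Enabling feature: rings C (O–C9–C11–C12–C13, tetrahydrofuran) and D (C13–C14=C15–O–C16, 2,3-dihydrofuran) form a 1,7-dioxaspiro[4.4]non-8-ene. The spiro carbon C13 bears the C9 oxygen and lies between C16–O and the enol-ether carbon C15. Ring D is therefore a cycloisomerized 3-butyn-1-ol (C16–OH onto C14≡C15), and ring C is what results when the C9 hydroxyl opens a C13–C16 oxirane.
2. Last disconnection: O–C15 and O9–C13 lead back to 18, a 9α-hydroxy decalin whose open CH2CH2 chain ends in a (13S)-2-ethynyloxirane. One operation closes rings C and D and sets C13 by inversion.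
3. Ring B: 6β-OAc from the Δ6 enol acetate (α-epoxidation, acyloxy shift with inversion); 9α-OH and 8α-Me from the 8-en-7-one (α-epoxidation, SmI2 opening); 7-one by allylic oxidation of the Δ8 alkene.
4. Side chain: alkyne from the epoxy aldehyde (Ohira–Bestmann), from Sharpless epoxidation of a 2-substituted allyl alcohol, from SN2 coupling of 11-bromodrim-8-ene with dilithiated methallyl alcohol.
5. Rings A and B (C5, C10) come from (−)-sclareol via drim-9(11)-en-8α-ol. Ring order: A and B (chiral pool), then C, then D, the last two in the final step.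

Key step: step 16

Assumption: the SMILES is read as (5S,6S,8S,9R,10S,13R), i.e. 6β-acetoxy-9α,13;15,16-diepoxylabd-14-en-7-one of the normal labdane series, so (−)-sclareol supplies C5 and C10; labdane numbering is used throughout.

## Route

Step 1
Reactants: 1 (−)-sclareol
Product: 2 8α-hydroxy-14,15-dinorlabdan-13-one
Conditions: OsO4 (2 mol %), NaIO4, THF/H2O, 45 °C
Reagents that add atoms: none
Why: Lemieux–Johnson cleavage of the vinyl group followed by periodate cleavage of the resulting α-hydroxy aldehyde excises C15 and C14 and leaves the C13 methyl ketone, with the 8α-hydroxyl and the ring stereocentres untouched.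

Step 2
Reactants: 2 8α-hydroxy-14,15-dinorlabdan-13-one
Product: 3 drim-9(11)-en-8α-ol
Conditions: hν (medium-pressure Hg lamp, quartz), hexane, 23 °C
Reagents that add atoms: none
Why: Norrish type 2 fragmentation, in which the excited C13 carbonyl abstracts the γ-hydrogen at C9 and the 1,4-biradical cleaves C11–C12 to give acetone and the exocyclic C9=C11 alkene without creating a stereocentre.

Step 3
Reactants: 3 drim-9(11)-en-8α-ol
Product: 4 11-bromodrim-8-ene
Conditions: PBr3, pyridine (cat.), Et2O, −10 to 0 °C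
Reagents that add atoms: phosphorus tribromide, BrP(Br)Br
Why: Bromination of the tertiary allylic alcohol with allylic transposition (SN2′-type) gives the primary allylic bromide with the more stable tetrasubstituted C8=C9 alkene; the C8 and C9 stereocentres erased here are rebuilt in steps 10 and 11.

Step 4
Reactants: 4 11-bromodrim-8-ene; 5 2-methylprop-2-en-1-ol
Product: 6 15-norlabda-8,13(16)-dien-14-ol
Conditions: 5 (2 equiv), n-BuLi (4 equiv), TMEDA, Et2O/hexane, 0 to 23 °C; then 4, THF, −78 to 0 °C
Reagents that add atoms: none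
Why: The O,C-dilithiated methallyl alcohol, an allyl anion with two equivalent CH2 termini, displaces the primary allylic bromide by SN2 at C11 (SN2′ attack at the fully substituted C8 is far more hindered), forming C11–C12 and delivering the 2-substituted allylic alcohol.

Step 5
Reactants: 6 15-norlabda-8,13(16)-dien-14-ol
Product: 7 (13S)-13,16-epoxy-15-norlabd-8-en-14-ol
Conditions: Ti(OiPr)4 (10 mol %), L-(+)-diethyl tartrate (12 mol %), t-BuOOH, 4 Å molecular sieves, CH2Cl2, −20 °C
Reagents that add atoms: tert-butyl hydroperoxide, CC(C)(C)OO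
Why: Sharpless asymmetric epoxidation, in which the titanium–(R,R)-tartrate catalyst oxidizes only the allylic-alcohol alkene (the C8=C9 alkene has no directing hydroxyl) and, by reagent control as for other 2-substituted allyl alcohols, gives the (13S)-oxirane.

Step 6
Reactants: 7 (13S)-13,16-epoxy-15-norlabd-8-en-14-ol
Product: 8 (13R)-13,16-epoxy-15-norlabd-8-en-14-al
Conditions: Dess–Martin periodinane, pyridine, CH2Cl2, 0 to 23 °C
Reagents that add atoms: none
Why: Dess–Martin oxidation of the primary alcohol under buffered conditions; the aldehyde has no α-hydrogen, so C13 cannot epimerize (the descriptor changes only through the priority switch).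

Step 7
Reactants: 8 (13R)-13,16-epoxy-15-norlabd-8-en-14-al
Product: 9 (13S)-13,16-epoxylabd-8-en-14-yne
Conditions: dimethyl (1-diazo-2-oxopropyl)phosphonate, K2CO3, MeOH, 0 to 23 °C
Reagents that add atoms: dimethyl (1-diazo-2-oxopropyl)phosphonate, COP(=O)(OC)C(=[N+]=[N-])C(C)=O
Why: Ohira–Bestmann homologation, in which the diazophosphonate anion adds to the aldehyde, loss of dimethyl phosphate and N2 gives an alkylidene carbene, and a 1,2-hydrogen shift delivers the terminal alkyne (C15) without touching the adjacent oxirane.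

Step 8
Reactants: 9 (13S)-13,16-epoxylabd-8-en-14-yne
Product: 10 (13S)-13,16-epoxy-15-(triisopropylsilyl)labd-8-en-14-yne
Conditions: n-BuLi, THF, −78 °C; then i-Pr3SiCl, −78 to 23 °C
Reagents that add atoms: chlorotriisopropylsilane, CC(C)[Si](Cl)(C(C)C)C(C)C
Why: Deprotonation and C-silylation of the terminal alkyne masks the acidic C–H for the enolate chemistry of step 13, and the bulky silyl alkyne survives the aqueous base of step 10.

Step 9
Reactants: 10 (13S)-13,16-epoxy-15-(triisopropylsilyl)labd-8-en-14-yne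
Product: 11 (13S)-13,16-epoxy-15-(triisopropylsilyl)labd-8-en-14-yn-7-one
Conditions: CrO3, 3,5-dimethylpyrazole, CH2Cl2, −20 °C
Reagents that add atoms: chromium trioxide, O=[Cr](=O)=O
Why: Allylic C–H oxidation with the CrO3–3,5-dimethylpyrazole complex converts the ring methylene C7, whose pseudo-axial hydrogens overlap with the C8=C9 π-bond, into the enone carbonyl; C11 is shielded by the quaternary C10 and the side chain.

Step 10
Reactants: 11 (13S)-13,16-epoxy-15-(triisopropylsilyl)labd-8-en-14-yn-7-one
Product: 12 (13S)-8α,9α;13,16-diepoxy-15-(triisopropylsilyl)labd-14-yn-7-one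
Conditions: H2O2 (30 % aq), NaOH, MeOH/THF, 0 to 23 °C
Reagents that add atoms: hydrogen peroxide, OO
Why: Weitz–Scheffer nucleophilic epoxidation, in which hydroperoxide adds to C9 axially on the α-face, anti to the angular C10 methyl, and the enolate closes onto oxygen, so the 8α,9α-epoxide fixes the 9α C–O bond.

Step 11
Reactants: 12 (13S)-8α,9α;13,16-diepoxy-15-(triisopropylsilyl)labd-14-yn-7-one
Product: 13 (8βH,13S)-13,16-epoxy-9α-hydroxy-15-(triisopropylsilyl)labd-14-yn-7-one
Conditions: SmI2 (2.2 equiv), THF/MeOH, −90 °C; then DBU (0.2 equiv), PhMe, 23 °C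
Reagents that add atoms: none
Why: SmI2 reduction of the α,β-epoxy ketone cleaves only the C8–O bond and leaves the 9α-hydroxyl in place, and C8, being α to the ketone, is brought by the amidine to the equatorial 8α-methyl epimer (an 8β-methyl would be 1,3-diaxial to the C10 methyl).

Step 12
Reactants: 13 (8βH,13S)-13,16-epoxy-9α-hydroxy-15-(triisopropylsilyl)labd-14-yn-7-one
Product: 14 (8βH,13S)-13,16-epoxy-15-(triisopropylsilyl)-9α-(trimethylsilyloxy)labd-14-yn-7-one
Conditions: N-(trimethylsilyl)imidazole, CH2Cl2, 23 °C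
Reagents that add atoms: N-(trimethylsilyl)imidazole, C[Si](C)(C)n1ccnc1
Why: Silylation of the hindered tertiary hydroxyl with a strong, non-basic silyl donor protects the β-hydroxy ketone from retro-aldol cleavage and from O-acylation in the next step without enolizing the ketone.

Step 13
Reactants: 14 (8βH,13S)-13,16-epoxy-15-(triisopropylsilyl)-9α-(trimethylsilyloxy)labd-14-yn-7-one
Product: 15 (8βH,13S)-13,16-epoxy-15-(triisopropylsilyl)-9α-(trimethylsilyloxy)labd-6-en-14-yn-7-yl acetate
Conditions: KN(SiMe3)2, THF, −78 °C; then Ac2O, −78 °C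
Reagents that add atoms: acetic anhydride, CC(=O)OC(C)=O
Why: Kinetic deprotonation at the C6 methylene (the C8 methine is flanked by the fully substituted C9) and O-acetylation of the potassium enolate give the Δ6 enol acetate.

Step 14
Reactants: 15 (8βH,13S)-13,16-epoxy-15-(triisopropylsilyl)-9α-(trimethylsilyloxy)labd-6-en-14-yn-7-yl acetate
Product: 17 (8βH,13S)-6β-acetoxy-13,16-epoxy-15-(triisopropylsilyl)-9α-(trimethylsilyloxy)labd-14-yn-7-one, via epoxy acetate 16 (not isolated)
Conditions: dimethyldioxirane (acetone solution), CH2Cl2, 0 °C; evaporate; PhMe, 110 °C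
Reagents that add atoms: dimethyldioxirane, CC1(C)OO1
Why: Epoxidation should occur on the α-face because the β-face at C6 is shielded by the syn-axial C4β and C10 methyls, and on heating the 7β-acetoxy group shifts to C6 in the concerted thermal rearrangement of enol ester epoxides, which inverts the migration terminus, so the acetate arrives on the β-face of C6 and the epoxide oxygen becomes the C7 ketone.

Step 15
Reactants: 17 (8βH,13S)-6β-acetoxy-13,16-epoxy-15-(triisopropylsilyl)-9α-(trimethylsilyloxy)labd-14-yn-7-one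
Product: 18 (8βH,13S)-6β-acetoxy-13,16-epoxy-9α-hydroxylabd-14-yn-7-one
Conditions: Bu4NF, AcOH (1:1), THF, 0 to 23 °C
Reagents that add atoms: none
Why: Fluoride cleaves both the Si–O and the Si–C(sp) bond, while the acetic acid buffer protects the β-hydroxy ketone from retro-aldol cleavage and the axial acetate, whose α-hydrogen is equatorial and poorly aligned for enolization, from epimerization.

Step 16
Reactants: 18 (8βH,13S)-6β-acetoxy-13,16-epoxy-9α-hydroxylabd-14-yn-7-one
Product: 20 (13R)-6β-acetoxy-9α,13;15,16-diepoxylabd-14-en-7-one (target), via tetrahydrofuran alkynol 19 (not isolated)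
Conditions: (+)-camphor-10-sulfonic acid (10 mol %), CH2Cl2, 0 °C; then Et3N, then (Et3N)Mo(CO)5 [preformed from Mo(CO)6 (30 mol %), Et3N, Et2O, hν 350 nm], 23 °C
Reagents that add atoms: none
Why: In the first stage the sulfonic acid activates the 2-alkyl-2-ethynyloxirane and the axial 9α-hydroxyl attacks C13 from the rear as the C13–O bond breaks (5-exo-tet), closing ring C and releasing the C16 oxygen as a primary alcohol, i.e. as a 3-butyn-1-ol. In the second stage, after the acid is quenched with Et3N, (Et3N)Mo(CO)5 converts the terminal alkyne into a molybdenum vinylidene whose electrophilic α-carbon C15 is captured by the C16 hydroxyl (formally 5-endo-dig), and protonolysis of the resulting cyclic oxacarbene/alkenyl-molybdenum releases the 2,3-dihydrofuran of ring D and the zerovalent catalyst. The closest known reaction types are the acid-catalysed intramolecular hydroxyl opening of alkynyl oxiranes at the propargylic carbon and the molybdenum-carbonyl/amine cycloisomerization of 1-alkyn-4-ols to 2,3-dihydrofurans. C13 is the only new stereocentre and is fixed by inversion of the (13S)-oxirane from step 5, so the 13R spiro centre is reagent-derived and not left to the weak facial bias of the decalin. The step needs attack at C13 and not at C16, which the five-membered transition state and the tertiary, alkyne-stabilized terminus secure, and it needs the oxirane to be consumed before the molybdenum is admitted, because a free alkynyl oxirane isomerizes under the same catalyst to the 3-substituted furan. The amine-buffered second stage and the fully substituted C13 should keep the acid-labile 3-alkoxy-2,3-dihydrofuran from ionizing to that furan, and the target is to be purified on base-washed silica.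

## Compound list

1 | (−)-sclareol, (13R)-labd-14-ene-8α,13-diol | C[C@]12CCCC(C)(C)[C@@H]1CC[C@@](C)(O)[C@@H]2CC[C@@](C)(O)C=C | starting material
2 | 8α-hydroxy-14,15-dinorlabdan-13-one | C[C@]12CCCC(C)(C)[C@@H]1CC[C@@](C)(O)[C@@H]2CCC(C)=O | intermediate
3 | drim-9(11)-en-8α-ol | C[C@]12CCCC(C)(C)[C@@H]1CC[C@@](C)(O)C2=C | intermediate
4 | 11-bromodrim-8-ene | CC1=C(CBr)[C@@]2(C)CCCC(C)(C)[C@@H]2CC1 | intermediate
5 | 2-methylprop-2-en-1-ol (methallyl alcohol) | CC(=C)CO | starting material
6 | 15-norlabda-8,13(16)-dien-14-ol | CC1=C(CCC(=C)CO)[C@@]2(C)CCCC(C)(C)[C@@H]2CC1 | intermediate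
7 | (13S)-13,16-epoxy-15-norlabd-8-en-14-ol | CC1=C(CC[C@@]3(CO3)CO)[C@@]2(C)CCCC(C)(C)[C@@H]2CC1 | intermediate
8 | (13R)-13,16-epoxy-15-norlabd-8-en-14-al | CC1=C(CC[C@@]3(CO3)C=O)[C@@]2(C)CCCC(C)(C)[C@@H]2CC1 | intermediate
9 | (13S)-13,16-epoxylabd-8-en-14-yne | CC1=C(CC[C@@]3(CO3)C#C)[C@@]2(C)CCCC(C)(C)[C@@H]2CC1 | intermediate
10 | (13S)-13,16-epoxy-15-(triisopropylsilyl)labd-8-en-14-yne | CC1=C(CC[C@@]3(CO3)C#C[Si](C(C)C)(C(C)C)C(C)C)[C@@]2(C)CCCC(C)(C)[C@@H]2CC1 | intermediate
11 | (13S)-13,16-epoxy-15-(triisopropylsilyl)labd-8-en-14-yn-7-one | CC1=C(CC[C@@]3(CO3)C#C[Si](C(C)C)(C(C)C)C(C)C)[C@@]2(C)CCCC(C)(C)[C@@H]2CC1=O | intermediate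
12 | (13S)-8α,9α;13,16-diepoxy-15-(triisopropylsilyl)labd-14-yn-7-one | C[C@]12O[C@@]1(CC[C@@]3(CO3)C#C[Si](C(C)C)(C(C)C)C(C)C)[C@@]1(C)CCCC(C)(C)[C@@H]1CC2=O | intermediate
13 | (8βH,13S)-13,16-epoxy-9α-hydroxy-15-(triisopropylsilyl)labd-14-yn-7-one | C1C(=O)[C@@H](C)[C@](O)(CC[C@@]3(CO3)C#C[Si](C(C)C)(C(C)C)C(C)C)[C@@]2(C)CCCC(C)(C)[C@H]12 | intermediate
14 | (8βH,13S)-13,16-epoxy-15-(triisopropylsilyl)-9α-(trimethylsilyloxy)labd-14-yn-7-one | C1C(=O)[C@@H](C)[C@](O[Si](C)(C)C)(CC[C@@]3(CO3)C#C[Si](C(C)C)(C(C)C)C(C)C)[C@@]2(C)CCCC(C)(C)[C@H]12 | intermediate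
15 | (8βH,13S)-13,16-epoxy-15-(triisopropylsilyl)-9α-(trimethylsilyloxy)labd-6-en-14-yn-7-yl acetate | C1=C(OC(C)=O)[C@@H](C)[C@](O[Si](C)(C)C)(CC[C@@]3(CO3)C#C[Si](C(C)C)(C(C)C)C(C)C)[C@@]2(C)CCCC(C)(C)[C@H]12 | intermediate
16 | (8βH,13S)-6α,7α;13,16-diepoxy-15-(triisopropylsilyl)-9α-(trimethylsilyloxy)labd-14-yn-7β-yl acetate | [C@@H]12O[C@@]2(OC(C)=O)[C@@H](C)[C@](O[Si](C)(C)C)(CC[C@@]3(CO3)C#C[Si](C(C)C)(C(C)C)C(C)C)[C@@]2(C)CCCC(C)(C)[C@H]12 | intermediate
17 | (8βH,13S)-6β-acetoxy-13,16-epoxy-15-(triisopropylsilyl)-9α-(trimethylsilyloxy)labd-14-yn-7-one | CC(=O)O[C@@H]1C(=O)[C@@H](C)[C@](O[Si](C)(C)C)(CC[C@@]3(CO3)C#C[Si](C(C)C)(C(C)C)C(C)C)[C@@]2(C)CCCC(C)(C)[C@H]12 | intermediate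
18 | (8βH,13S)-6β-acetoxy-13,16-epoxy-9α-hydroxylabd-14-yn-7-one | CC(=O)O[C@@H]1C(=O)[C@@H](C)[C@](O)(CC[C@@]3(CO3)C#C)[C@@]2(C)CCCC(C)(C)[C@H]12 | intermediate
19 | (8βH,13R)-6β-acetoxy-9α,13-epoxy-16-hydroxylabd-14-yn-7-one | CC(=O)O[C@@H]1C(=O)[C@@H](C)[C@]2(CC[C@](CO)(C#C)O2)[C@@]2(C)CCCC(C)(C)[C@H]12 | intermediate
20 | (8βH,13R)-6β-acetoxy-9α,13;15,16-diepoxylabd-14-en-7-one, CNP0224709.1 | CC(=O)O[C@@H]1C(=O)[C@@H](C)[C@]2(CC[C@]3(C=COC3)O2)[C@@]2(C)CCCC(C)(C)[C@H]12 | target

## Step count and risks

Total step count: 16. Longest linear sequence: 16 steps (1 to 20); compound 5 is used as purchased.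

Steps most likely to fail:

**Step 16.** In the molybdenum stage the vinylidene may form and turn over slowly at the hindered, neopentyl-type alkynol. Long contact of the product with the metal could then ionize the allylic C13–O bond and aromatize ring D to the 3-substituted furan. The fallback sets out from 19 and returns at 20. The acid stage alone is run and 19 is isolated. Anti-Markovnikov hydroboration of its terminal alkyne with (c-C6H11)2BH at 0 °C, where the hindered C7 ketone should be spared, and oxidation with NaBO3 give the C15 aldehyde. This closes onto the C16 hydroxyl to the lactol (8βH,13R)-6β-acetoxy-9α,13;15,16-diepoxy-15-hydroxylabdan-7-one F1, so the O–C15 bond is made by hemiacetal formation instead of by the vinylidene. MsCl/Et3N in CH2Cl2 then dehydrates the lactol through its anomeric sulfonate to the enol ether 20.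

**Step 14.** Facial selectivity in the epoxidation of the enol acetate may be poor, because the axial 9α-silyloxy group screens the α-face at C7 while the two axial methyls screen the β-face at C6. After the stereospecific shift, a β-epoxide would surface as the 6α-acetate. The fallback sets out from 15 and returns at 18; it replaces steric control by hydroxyl direction. The O-silyl group is removed selectively (citric acid, MeOH, 0 °C) to give (8βH,13S)-13,16-epoxy-9α-hydroxy-15-(triisopropylsilyl)labd-6-en-14-yn-7-yl acetate F2. Its free homoallylic 9α-hydroxyl then directs mCPBA (NaHCO3 buffer, CH2Cl2, 0 °C) to the α-face by hydrogen bonding, giving (8βH,13S)-6α,7α;13,16-diepoxy-9α-hydroxy-15-(triisopropylsilyl)labd-14-yn-7β-yl acetate F3. Heating in PhMe as before gives (8βH,13S)-6β-acetoxy-13,16-epoxy-9α-hydroxy-15-(triisopropylsilyl)labd-14-yn-7-one F4. Bu4NF/AcOH then removes the alkynyl silyl group and the route is rejoined at 18.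

**Step 10.** Conjugate addition of hydroperoxide to the tetrasubstituted β-carbon C9, next to the quaternary C10, may be too slow, so that base-mediated side reactions take over. The fallback sets out from 11 and returns at 12; it replaces the nucleophilic epoxidation by a hydroxyl-directed electrophilic one. 1,2-Reduction with the bulky hydride LiBH(s-Bu)3 (THF, −78 °C; attack on the β-face as with 7-keto steroids) should give the pseudo-axial allylic alcohol (13S)-13,16-epoxy-15-(triisopropylsilyl)labd-8-en-14-yn-7α-ol F5. VO(acac)2/t-BuOOH then epoxidizes the tetrasubstituted alkene syn to that hydroxyl, again on the α-face, to (13S)-8α,9α;13,16-diepoxy-15-(triisopropylsilyl)labd-14-yn-7α-ol F6. Dess–Martin oxidation returns the epoxy ketone 12.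

Further compounds
F1 | step 16 | (8βH,13R)-6β-acetoxy-9α,13;15,16-diepoxy-15-hydroxylabdan-7-one | CC(=O)O[C@@H]1C(=O)[C@@H](C)[C@]2(CC[C@]3(CC(O)OC3)O2)[C@@]2(C)CCCC(C)(C)[C@H]12
F2 | step 14 | (8βH,13S)-13,16-epoxy-9α-hydroxy-15-(triisopropylsilyl)labd-6-en-14-yn-7-yl acetate | C1=C(OC(C)=O)[C@@H](C)[C@](O)(CC[C@@]3(CO3)C#C[Si](C(C)C)(C(C)C)C(C)C)[C@@]2(C)CCCC(C)(C)[C@H]12
F3 | step 14 | (8βH,13S)-6α,7α;13,16-diepoxy-9α-hydroxy-15-(triisopropylsilyl)labd-14-yn-7β-yl acetate | [C@@H]12O[C@@]2(OC(C)=O)[C@@H](C)[C@](O)(CC[C@@]3(CO3)C#C[Si](C(C)C)(C(C)C)C(C)C)[C@@]2(C)CCCC(C)(C)[C@H]12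
F4 | step 14 | (8βH,13S)-6β-acetoxy-13,16-epoxy-9α-hydroxy-15-(triisopropylsilyl)labd-14-yn-7-one | CC(=O)O[C@@H]1C(=O)[C@@H](C)[C@](O)(CC[C@@]3(CO3)C#C[Si](C(C)C)(C(C)C)C(C)C)[C@@]2(C)CCCC(C)(C)[C@H]12
F5 | step 10 | (13S)-13,16-epoxy-15-(triisopropylsilyl)labd-8-en-14-yn-7α-ol | CC1=C(CC[C@@]3(CO3)C#C[Si](C(C)C)(C(C)C)C(C)C)[C@@]2(C)CCCC(C)(C)[C@@H]2C[C@H]1O
F6 | step 10 | (13S)-8α,9α;13,16-diepoxy-15-(triisopropylsilyl)labd-14-yn-7α-ol | C[C@]12O[C@@]1(CC[C@@]3(CO3)C#C[Si](C(C)C)(C(C)C)C(C)C)[C@@]1(C)CCCC(C)(C)[C@@H]1C[C@H]2O
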